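**Strategy.** The isoflavone is cut at C3–C4 of the pyranone (C) ring. C4 is a carbonyl carbon, and C3, which carries the chromenyl B ring, is treated as a masked ketone carbon whose oxygen is lost later as water. A triazolium-carbene crossed benzoin inverts the polarity of a salicylaldehyde formyl group (future C4) so that it adds to a tethered aryl ketone (future C3). This forms the C3–C4 bond and the C ring in one operation, as a 3-hydroxychroman-4-one. The precursor is the 4-O-MOM salicylaldehyde whose 2-oxygen carries a CH2–C(=O)–(8-methoxy-2,2-dimethylchromen-6-yl) arm. Dehydration across C2–C3 and MOM removal finish the synthesis.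

Key step: step 6

Assumption: the target SMILES holds no stereocentre and no configurable double bond, so the compound is achiral and needs no enantiocontrol. The carbinol centre made in step 6 is deliberately racemic and is erased in step 7.

**Step 1**
Reactants: 1 acetovanillone; 2 3-chloro-3-methylbut-1-yne
Product: 3 1-{3-methoxy-4-[(2-methylbut-3-yn-2-yl)oxy]phenyl}ethan-1-one
Conditions: 2 (1.5 equiv), DBU, CuCl2·2H2O (cat.), MeCN, 0 °C → rt
Reagents that add atoms: none
Why: Copper-catalysed O-propargylation of a phenoxide by a tertiary propargylic chloride is the standard entry to aryl 1,1-dimethylpropargyl ethers and tolerates the para-acetyl group.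

**Step 2**
Reactants: 3 1-{3-methoxy-4-[(2-methylbut-3-yn-2-yl)oxy]phenyl}ethan-1-one
Product: 4 1-(8-methoxy-2,2-dimethyl-2H-chromen-6-yl)ethan-1-one
Conditions: PhNEt2, 190 °C
Reagents that add atoms: none
Why: Aryl propargyl Claisen rearrangement, 1,5-hydrogen shift and oxa-6π electrocyclisation should give the 2,2-dimethylchromene, and since only one ortho position is free the acetyl group must end at C6 and the methoxy group at C8.

**Step 3**
Reactants: 4 1-(8-methoxy-2,2-dimethyl-2H-chromen-6-yl)ethan-1-one
Product: 6 2-bromo-1-(8-methoxy-2,2-dimethyl-2H-chromen-6-yl)ethan-1-one, via trimethylsilyl enol ether 5 (not isolated)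
Conditions: TMSOTf (1.15 equiv), Et3N (1.3 equiv), CH2Cl2, 0 °C; then NBS (1.05 equiv), −78 → 0 °C; aq. NaHCO3/Na2S2O3 work-up
Reagents that add atoms: N-bromosuccinimide, O=C1CCC(=O)N1Br; trimethylsilyl trifluoromethanesulfonate, C[Si](C)(C)OS(=O)(=O)C(F)(F)F (its silyl group is held only in 5)
Why: Soft enolisation gives the only possible silyl enol ether, which is far more nucleophilic than the chromene C3=C4 bond or the arene, so one equivalent of NBS at low temperature should brominate only the α-carbon (silyl enol ether halogenation).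

**Step 4**
Reactants: 7 2,4-dihydroxybenzaldehyde
Product: 8 2-hydroxy-4-(methoxymethoxy)benzaldehyde
Conditions: MOMCl (1.05 equiv), K2CO3, acetone, 0 °C → rt
Reagents that add atoms: chloromethyl methyl ether, COCCl
Why: In this Williamson-type alkylation the 2-OH is held in a hydrogen bond to the formyl oxygen and is less acidic than the 4-OH, so one equivalent of MOMCl should mask only O4, giving an ether that is inert to carbonate, amine and carbene and leaves under mild acid.

**Step 5**
Reactants: 6 2-bromo-1-(8-methoxy-2,2-dimethyl-2H-chromen-6-yl)ethan-1-one; 8 2-hydroxy-4-(methoxymethoxy)benzaldehyde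
Product: 9 2-[2-(8-methoxy-2,2-dimethyl-2H-chromen-6-yl)-2-oxoethoxy]-4-(methoxymethoxy)benzaldehyde
Conditions: K2CO3 (1.2 equiv), acetone, rt; quench on consumption of 6
Reagents that add atoms: none
Why: Williamson etherification of the remaining phenol with the very reactive phenacyl-type bromide should proceed at room temperature, where the follow-up Rap–Stoermer aldol condensation to a benzofuran is slow.

**Step 6**
Reactants: 9 2-[2-(8-methoxy-2,2-dimethyl-2H-chromen-6-yl)-2-oxoethoxy]-4-(methoxymethoxy)benzaldehyde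
Product: 10 rac-3-hydroxy-3-(8-methoxy-2,2-dimethyl-2H-chromen-6-yl)-7-(methoxymethoxy)-2,3-dihydro-4H-chromen-4-one
Conditions: 2-(pentafluorophenyl)-6,7-dihydro-5H-pyrrolo[2,1-c][1,2,4]triazol-2-ium tetrafluoroborate (10 mol%), Et3N (20 mol%), toluene, rt, N2
Reagents that add atoms: none
Why: Et3N frees the triazolylidene, which adds to the formyl group of 9 and after proton transfer gives the Breslow enaminol, whose former carbonyl carbon (future C4) attacks the tethered ketone carbon (future C3); collapse of the adduct restores the C4 ketone and releases the carbene. This is the known carbene-catalysed intramolecular crossed aldehyde–ketone benzoin of 2-(2-aryl-2-oxoethoxy)benzaldehydes to 3-hydroxychroman-4-ones. The pyranone ring closes in a 6-exo-trig mode, the ketone oxygen staying outside the ring. The new C3 carbinol centre forms racemic because the catalyst is achiral, which is harmless since step 7 flattens it. Chemoselectivity comes from the substrate: only the aldehyde has the formyl hydrogen needed to become an acyl anion, and the six-membered intramolecular path should beat aldehyde homo-coupling. The competing base-mediated aldol condensation to a 2-aroylbenzofuran is held back by the acidic N-C6F5 triazolium, which needs only a substoichiometric tertiary amine in a non-polar solvent.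

**Step 7**
Reactants: 10 rac-3-hydroxy-3-(8-methoxy-2,2-dimethyl-2H-chromen-6-yl)-7-(methoxymethoxy)-2,3-dihydro-4H-chromen-4-one
Product: 11 3-(8-methoxy-2,2-dimethyl-2H-chromen-6-yl)-7-(methoxymethoxy)-4H-chromen-4-one
Conditions: SOCl2 (1.5 equiv), pyridine, CH2Cl2, 0 °C → rt
Reagents that add atoms: none
Why: The tertiary benzylic carbinol is converted to its chlorosulfite and eliminated by pyridine toward C2, the only carbon with β-hydrogens, driven by formation of the conjugated 4-pyranone (classical SOCl2/pyridine dehydration of a tertiary α-ketol).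

**Step 8**
Reactants: 11 3-(8-methoxy-2,2-dimethyl-2H-chromen-6-yl)-7-(methoxymethoxy)-4H-chromen-4-one
Product: 12 7-hydroxy-3-(8-methoxy-2,2-dimethyl-2H-chromen-6-yl)-4H-chromen-4-one
Conditions: 3 M aq. HCl, MeOH, 50 °C
Reagents that add atoms: none
Why: Acid-catalysed acetal exchange with methanol should cleave the MOM ether under conditions that the 2,2-dimethylchromene, the aryl methyl ether and the chromone tolerate.

**Compound list**
1 | acetovanillone | CC(=O)c1ccc(O)c(OC)c1 | starting material
2 | 3-chloro-3-methylbut-1-yne | CC(C)(Cl)C#C | starting material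
3 | 1-{3-methoxy-4-[(2-methylbut-3-yn-2-yl)oxy]phenyl}ethan-1-one | CC(=O)c1ccc(OC(C)(C)C#C)c(OC)c1 | intermediate
4 | 1-(8-methoxy-2,2-dimethyl-2H-chromen-6-yl)ethan-1-one | CC(=O)c1cc(OC)c2OC(C)(C)C=Cc2c1 | intermediate
5 | [1-(8-methoxy-2,2-dimethyl-2H-chromen-6-yl)ethenyl]oxy(trimethyl)silane | C=C(O[Si](C)(C)C)c1cc(OC)c2OC(C)(C)C=Cc2c1 | intermediate (not isolated)
6 | 2-bromo-1-(8-methoxy-2,2-dimethyl-2H-chromen-6-yl)ethan-1-one | O=C(CBr)c1cc(OC)c2OC(C)(C)C=Cc2c1 | intermediate
7 | 2,4-dihydroxybenzaldehyde | O=Cc1ccc(O)cc1O | starting material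
8 | 2-hydroxy-4-(methoxymethoxy)benzaldehyde | COCOc1ccc(C=O)c(O)c1 | intermediate
9 | 2-[2-(8-methoxy-2,2-dimethyl-2H-chromen-6-yl)-2-oxoethoxy]-4-(methoxymethoxy)benzaldehyde | COCOc1ccc(C=O)c(OCC(=O)c2cc(OC)c3OC(C)(C)C=Cc3c2)c1 | intermediate
10 | rac-3-hydroxy-3-(8-methoxy-2,2-dimethyl-2H-chromen-6-yl)-7-(methoxymethoxy)-2,3-dihydro-4H-chromen-4-one | COCOc1ccc2c(c1)OCC(O)(c1cc(OC)c3OC(C)(C)C=Cc3c1)C2=O | intermediate
11 | 3-(8-methoxy-2,2-dimethyl-2H-chromen-6-yl)-7-(methoxymethoxy)-4H-chromen-4-one | COCOc1ccc2c(c1)occ(-c1cc(OC)c3OC(C)(C)C=Cc3c1)c2=O | intermediate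
12 | 7-hydroxy-3-(8-methoxy-2,2-dimethyl-2H-chromen-6-yl)-4H-chromen-4-one | COc1cc(-c2coc3cc(O)ccc3c2=O)cc2c1OC(C)(C)C=C2 | target

**Step count.** Total: 8 steps. Longest linear sequence: 7 steps (1, 2, 3, 5, 6, 7, 8 from acetovanillone); step 4 is a one-step side branch.

**Steps most likely to fail**

Step 6. The base-triggered intramolecular aldol condensation may outrun carbene addition, or the Breslow intermediate may add too slowly to the electron-rich, para-alkoxy-substituted aryl ketone so that conversion stalls. The fallback sets out from 2 and comes back at 11. It gives up the C3–C4 closure and joins the B ring to a finished chromone at C3 by Suzuki–Miyaura coupling. Commercial 4-bromo-2-methoxyphenol would be propargylated with 2 (DBU, cat. CuCl2, MeCN) to 4-bromo-2-methoxy-1-[(2-methylbut-3-yn-2-yl)oxy]benzene F1. Heating (PhNEt2, 190 °C) should give 6-bromo-8-methoxy-2,2-dimethyl-2H-chromene F2. Miyaura borylation (B2pin2, Pd(dppf)Cl2, KOAc, dioxane, 90 °C) should give 2-(8-methoxy-2,2-dimethyl-2H-chromen-6-yl)-4,4,5,5-tetramethyl-1,3,2-dioxaborolane F3. In parallel, commercial 2,4-dihydroxyacetophenone would be protected (MOMCl, K2CO3, acetone) to 1-[2-hydroxy-4-(methoxymethoxy)phenyl]ethan-1-one F4. Condensation with DMF dimethyl acetal (90 °C) should give (E)-3-(dimethylamino)-1-[2-hydroxy-4-(methoxymethoxy)phenyl]prop-2-en-1-one F5. Cyclisation with I2/pyridine in CHCl3 should give 3-iodo-7-(methoxymethoxy)-4H-chromen-4-one F6. Coupling of F3 with F6 (Pd(dppf)Cl2, aq. Na2CO3, DME, 80 °C) should give 11.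

Step 3. Electrophilic bromine may add to the electron-rich chromene C3=C4 bond, or the α-carbon may be brominated twice. The fallback sets out from 2 and comes back at 9. It makes the halomethyl ketone by C–C bond formation, so no electrophilic halogen meets the chromene. Commercial methyl vanillate would be propargylated with 2 (DBU, cat. CuCl2, MeCN) to methyl 3-methoxy-4-[(2-methylbut-3-yn-2-yl)oxy]benzoate F7. Heating (PhNEt2, 190 °C) should give methyl 8-methoxy-2,2-dimethyl-2H-chromene-6-carboxylate F8. Chloromethyllithium made in situ (ICH2Cl, MeLi·LiBr, THF, −78 °C) should convert the ester to 2-chloro-1-(8-methoxy-2,2-dimethyl-2H-chromen-6-yl)ethan-1-one F9. This chloride would alkylate 8 (K2CO3, cat. NaI, acetone, rt) to give 9.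

Step 7. Ionisation next to the carbonyl may divert into α-ketol rearrangement with ring contraction, or into substitution by chloride instead of elimination. The fallback sets out from 10 and comes back at 11. It removes the hydroxyl reductively and then re-oxidises. SmI2 (THF/MeOH, −78 °C) should cleave the α-C–O bond of the ketol to give rac-3-(8-methoxy-2,2-dimethyl-2H-chromen-6-yl)-7-(methoxymethoxy)-2,3-dihydro-4H-chromen-4-one F10. DDQ (dioxane, reflux) should then dehydrogenate C2–C3 to give 11.

**Further compounds**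
F1 | step 6 | 4-bromo-2-methoxy-1-[(2-methylbut-3-yn-2-yl)oxy]benzene | COc1cc(Br)ccc1OC(C)(C)C#C
F2 | step 6 | 6-bromo-8-methoxy-2,2-dimethyl-2H-chromene | COc1cc(Br)cc2C=CC(C)(C)Oc12
F3 | step 6 | 2-(8-methoxy-2,2-dimethyl-2H-chromen-6-yl)-4,4,5,5-tetramethyl-1,3,2-dioxaborolane | COc1cc(B2OC(C)(C)C(C)(C)O2)cc2C=CC(C)(C)Oc12
F4 | step 6 | 1-[2-hydroxy-4-(methoxymethoxy)phenyl]ethan-1-one | CC(=O)c1ccc(OCOC)cc1O
F5 | step 6 | (E)-3-(dimethylamino)-1-[2-hydroxy-4-(methoxymethoxy)phenyl]prop-2-en-1-one | CN(C)/C=C/C(=O)c1ccc(OCOC)cc1O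
F6 | step 6 | 3-iodo-7-(methoxymethoxy)-4H-chromen-4-one | COCOc1ccc2c(c1)occ(I)c2=O
F7 | step 3 | methyl 3-methoxy-4-[(2-methylbut-3-yn-2-yl)oxy]benzoate | COC(=O)c1ccc(OC(C)(C)C#C)c(OC)c1
F8 | step 3 | methyl 8-methoxy-2,2-dimethyl-2H-chromene-6-carboxylate | COC(=O)c1cc(OC)c2OC(C)(C)C=Cc2c1
F9 | step 3 | 2-chloro-1-(8-methoxy-2,2-dimethyl-2H-chromen-6-yl)ethan-1-one | O=C(CCl)c1cc(OC)c2OC(C)(C)C=Cc2c1
F10 | step 7 | rac-3-(8-methoxy-2,2-dimethyl-2H-chromen-6-yl)-7-(methoxymethoxy)-2,3-dihydro-4H-chromen-4-one | COCOc1ccc2c(c1)OCC(c1cc(OC)c3OC(C)(C)C=Cc3c1)C2=O
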